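The constants belong to no real substance; the run is a simulation.

With a small charge of substrate, I asked which way of adding things sends the largest part of it to the side product.

    substrate + partner → intermediate A (k1 = 24.7 M⁻¹ s⁻¹)
    second reagent + intermediate A → intermediate B (k2 = 68.9 M⁻¹ s⁻¹)
    third reagent + intermediate B → target (k3 = 12.9 M⁻¹ s⁻¹)
    substrate + second reagent → side product (k4 = 63.1 M⁻¹ s⁻¹)
    third reagent → decomposition product (k5 = 4.23 × 10⁻⁵ s⁻¹)
    2 substrate → self-condensation product (k6 = 313 M⁻¹ s⁻¹)

| setting | midnight | dawn | dusk | summer |
|---|---|---|---|---|
| substrate | 2.0 mM | 2.0 mM (fed, over 6.0 s) | 2.0 mM | 2.0 mM |
| partner | 1.50 equiv | 1.50 equiv | 1.50 equiv | 1.50 equiv |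
| second reagent | 1.05 equiv (fed, over 6.0 s) | 1.05 equiv | 1.05 equiv | 1.05 equiv (fed, over 1.5 s) |
| third reagent | 4.00 equiv | 4.00 equiv | 4.00 equiv | 4.00 equiv |
| time | 8.0 s | 8.0 s | 8.0 s | 8.0 s |
| remark | all else is in the flask from the start; the feed brings no volume worth counting | all else is in the flask from the start; the feed brings no volume worth counting | everything together at the start | all else is in the flask from the start; the feed brings no volume worth counting |

- percentages count the substrate that a species holds: one self-condensation product counts as two
- where a step has two of a species, its rate is k times that concentration squared, and two are used at each turn
- run time (midnight): 8.0 s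

1. the flask that comes out highest in amount of side product, in percent of the substrate charged; "all alike" if 1.5 percentage points covers them all (midnight / dawn / dusk / summer / all alike)
2. amount of side product at the end, in percent of the substrate charged, midnight
3. amount of side product at the end, in percent of the substrate charged, dawn
4. amount of side product at the end, in percent of the substrate charged, dusk
5. amount of side product at the end, in percent of the substrate charged, summer

I first turned the constants into rates per substrate at the charged amounts. Partner and second reagent together take substrate at 0.207 s⁻¹, and the side step's part of that is 0.133 s⁻¹. Self-condensation takes it at 1.25 s⁻¹ at the full charge, and this rate falls as the substrate falls.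

In dusk, the side step's part of the substrate lost starts at 9.13 % and climbs as the substrate drops. Averaged over the substrate, with partner and second reagent held at their charges, it comes to 20.7 %.

In dawn, the substrate enters at 0.333 mM s⁻¹ and should settle at a quasi-steady level L, where its losses match the feed. Those losses are the first-order rate times L plus the self-condensation rate, which goes with L squared, so L is 0.583 mM. The feed-level side share φ is the side step's rate at L divided by the feed, 23.2 %. That stands above the dusk average, so I put dawn first.

In midnight and summer, self-condensation runs at the start with no second reagent present. Its rate is faster than the slow feed's pace of 0.167 s⁻¹, so I ranked summer third and midnight last, without figures.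

The forecast named dawn, with 6.8 % for midnight, 22 % for dawn, 17.2 % for dusk and 12.5 % for summer, on the ground that feeding substrate “keeps substrate low, which suppresses self-condensation”. Its dusk figure lay below my average, and its dawn figure lay below my φ.

The simulation gave 6.86 % for midnight, 20.6 % for dawn, 17.4 % for dusk and 12.5 % for summer, so dawn came out highest, and every forecast figure held within its tolerance.

Dawn's lead over midnight was 14 percentage points, and with the path to self-condensation product taken away it shrank to 4.8 points, the largest single effect. With 13 % of the substrate still unreacted in dawn, φ times the part consumed is 20.2 %, beside the 20.6 % found. For the neighbouring dawn flask with 0.630 equiv of second reagent, the same reckoning gives L = 0.617 mM and φ = 14.7 %. With 14.3 % of its substrate left, that makes 12.6 %, and the flask gave 12.9 %.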